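**Remark on numbering and one assumption:** lignan locants are used throughout. C7/C7' are the two carbinol carbons, C8/C8' are oxolane C3/C4, and C9/C9' are oxolane C2/C5. Read from the SMILES, the target 14 is (7S,8R,8'R,7'S), i.e. (S,S)-[(3R,4R)-oxolane-3,4-diyl]bis[(4-hydroxy-3-methoxyphenyl)methanol]. The silyl-protected vanillin 2 is assumed to be made rather than bought.

## The problem

Target 14 is a trans-3,4-disubstituted oxolane whose two identical arms are secondary benzylic carbinols. Four contiguous stereocenters (C7, C8, C8', C7') lie on a branched six-carbon chain. A C2 axis runs through the ring oxygen O1 and the midpoint of the C3–C4 bond, so only two stereocenters are independent: the C7/C8 pair, which is syn in the aldol sense, and its copy. The carbinol carbons are exocyclic and rotate freely, so a preformed ring cannot be relied on to control them. C7 and C8 are best set together in one closed transition state on an open chain, and the trans relationship C8/C8' then follows from doing the same thing twice in the same sense. The feature that makes this possible is that ring atoms C2–C3–C4–C5 (C9–C8–C8'–C9') are the four carbons of succinic acid at the diol oxidation level, bisected by the C2 axis. Each carbinol carbon is β to a ring CH2–O carbon, so the molecule holds two aldol retrons that share one C4 unit. Ring closure must join the two primary oxygens (9-O-9') and not a benzylic oxygen to C9' (the furofuran mode). The free para-hydroxybenzylic alcohols ionize to quinone methides with acid, or with base and heat, and are at risk under hydrogenolysis, so the end of the route must be neutral and must not break a C–O bond at C7.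

## Retrosynthesis

**14 ⇒ 13.** Only four O–Si bonds are cut. Phenols are carried as triisopropylsilyl ethers and carbinols as tert-butyldimethylsilyl ethers, so one buffered fluoride treatment ends the synthesis. Benzyl ethers were set aside because their hydrogenolysis endangers the benzylic C–O bonds. The forward step only has to be mild.

**13 ⇒ 11 (through monotosylate 12).** The ring bond O1–C2 is cut. A C–O closure at a CH2 group touches no stereocenter and leaves an open chain on which acyclic stereocontrol can work, which a ring C–C disconnection or a cycloaddition would not. Diol 11 is C2-symmetric, so its two CH2OH groups are homotopic and activation of either gives the same monotosylate 12. The forward reaction must let only the primary oxygen attack; the benzylic oxygens are silylated and silent.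

**11 ⇒ 10 ⇒ 9.** C9 and C9' are raised from CH2OH to the acyl level (imides), and the benzylic silyl ethers go back to hydroxyls. Silylating 9 before reduction distinguishes benzylic from primary oxygens without any selective protection. In 9 each carbinol is β to an imide carbonyl that carries a chiral auxiliary. The forward reduction must attack the exocyclic carbonyls only.

**9 ⇒ 6 + two molecules of 2 (through bis-enol borinate 7 and bis-aldol borinate 8).** Both C7–C8 and C7'–C8' are cut at once. Cutting C8–C8' instead would require each half to be made enantiopure first and then joined by a radical-type coupling. Cutting one aldol bond at a time gives unsymmetrical intermediates and twice the operations. The precursor is far simpler: bis-imide 6 is succinic acid flanked by two copies of a commercial auxiliary, with no stereocenter in the chain, and aldehyde 2 is protected vanillin. The forward reaction must enolize both arms, add each with syn selectivity, and add in the same facial sense twice. Its product holds all twenty carbons and all four stereocenters of the target.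

**6 ⇒ 3 + 4 (through lithium salt 5); 2 ⇒ 1.** Two N–acyl bonds and one O–Si bond are cut. Oxazolidinone 3, succinyl chloride 4 and vanillin 1 are commercial. The forward steps are a twofold N-acylation and a phenol silylation.

## Roads not taken

**Alternative 1:** (the most obvious) cut C8'–C7' and C8–C7 one after the other on a 9,9'-lactone. The forward key step is conjugate addition of the lithiated dithiane A1 to 2(5H)-furanone, followed by aldol trapping of the lactone enolate with aldehyde 2, to give the trans-lactone A2. The chosen plan is better for four reasons.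
- The butenolide is achiral, so absolute configuration needs an extra auxiliary on the ring or a chiral ligand.
- The carbinol center from a lactone-enolate aldol is weakly controlled, and the other benzylic carbon arrives as a masked ketone that must be unmasked next to electron-rich arenes and reduced under 1,2-induction.
- The lactone carbonyl must then be taken down to CH2 in the presence of two benzylic oxygens.
- The two identical halves are made by three different reactions, so the C2 axis is not used and the route is several steps longer.

**Alternative 2:** cut C8–C8' in the biomimetic sense. The forward key step is one-electron oxidation of ferulic acid (FeCl3/O2 or a peroxidase) to the racemic dilactone A3, which has the right relative configuration at all four centers. Reduction gives the racemic tetraol A4, and 9-O-9' closure would follow. The chosen plan is better for three reasons.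
- The radical coupling has no handle for absolute control, so a resolution would discard half the material.
- The coupling is unselective among the 8–8, 8–5 and 8–O modes.
- A4 has four hydroxyls beside free phenols, and any acid closes the ether from the benzylic carbons (the furofuran mode) rather than from the primary ones.

The chosen route reaches the same array in protected form (11) as one enantiomer, with the two kinds of hydroxyl already told apart.

**Alternative 3:** keep the ring and cut at the carbinol stereocenters. The forward key step is a two-directional asymmetric reduction of the (3R,4R)-diketone A5. The ring would come from a carbonyl ylide cycloaddition to a fumarate bearing auxiliaries, or from resolved trans-oxolane-3,4-dicarboxylic acid. The chosen plan is better for three reasons.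
- Ring and carbinol stereocenters are set in two separate events.
- Each ketone α-carbon carries two ring branches of similar size (C9H2 and C8'H), so substrate induction is weak and a chiral reductant must do the work twice.
- The α-centers can epimerize, and the sequence is longer and less convergent.

Key step: step 3

## Route

Step 1
Reactants: 1 vanillin (4-hydroxy-3-methoxybenzaldehyde)
Product: 2 3-methoxy-4-(triisopropylsilyloxy)benzaldehyde
Conditions: TIPSCl (1.1 equiv), imidazole (2 equiv), DMF, 0 °C to rt
Reagents that add atoms: chlorotriisopropylsilane (TIPSCl), CC(C)[Si](Cl)(C(C)C)C(C)C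
Why: Silylation of a phenol; the bulky aryl silyl ether should withstand the amine base, peroxide work-up, borohydride and pyridine of steps 3 to 6 and leave with fluoride at the end.

Step 2
Reactants: 3 (S)-4-benzyl-1,3-oxazolidin-2-one (2 equiv); 4 succinyl chloride (butanedioyl dichloride, 1 equiv)
Product: 6 1,4-bis[(4S)-4-benzyl-2-oxo-1,3-oxazolidin-3-yl]butane-1,4-dione, via N-lithio oxazolidinone 5 (not isolated)
Conditions: n-BuLi (1 equiv per 3), THF, −78 °C; then 4, −78 °C to 0 °C
Reagents that add atoms: none
Why: N-acylation of a lithiated oxazolidinone with an acid chloride, carried out at both ends of the C4 diacid chloride; no stereocenter is formed and the auxiliary center is not at risk at low temperature.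

Step 3
Reactants: 6 1,4-bis[(4S)-4-benzyl-2-oxo-1,3-oxazolidin-3-yl]butane-1,4-dione; 2 3-methoxy-4-(triisopropylsilyloxy)benzaldehyde (2.4 equiv)
Product: 9 (2S,3S)-1,4-bis[(4S)-4-benzyl-2-oxo-1,3-oxazolidin-3-yl]-2,3-bis[(S)-hydroxy(3-methoxy-4-triisopropylsilyloxyphenyl)methyl]butane-1,4-dione, via bis-enol borinate 7 (not isolated), via bis-aldol borinate 8 (not isolated)
Conditions: Bu2BOTf (2.4 equiv), iPr2NEt (2.8 equiv), CH2Cl2, 0 °C; then 2, −78 °C to 0 °C; then pH 7 phosphate buffer, MeOH, 30% H2O2, 0 °C
Reagents that add atoms: none
Why: Soft enolization of both imide arms (Bu2BOTf binds each imide carbonyl and iPr2NEt removes one proton from each CH2) should give the bis-(Z)-enol borinate 7, and each enolate then adds to one aldehyde through a closed chair transition state of the Zimmerman–Traxler type with boron bridging the enolate and aldehyde oxygens, i.e. the Evans syn-aldol reaction run twice in one flask. The closest known reaction type is the dibutylboron aldol of N-acyloxazolidinones, including succinate-derived imides and imides with a branched β-carbon, which is what the second addition amounts to once the first has taken place. No ring is closed in this step. C8 and C7 are set together by the first auxiliary: the Z-enolate geometry gives the syn relationship, and the benzyl group of the dipole-opposed oxazolidinone blocks one enolate face, so that the (S)-auxiliary leads to the (2S,3S)-type syn aldol. C8' and C7' are set in the same way by the second auxiliary, and because the two auxiliaries are identical and the two arms are related by the C2 axis, both events ask for the same sense and should deliver the C2-symmetric borinate 8. The selectivity needed is auxiliary control over the new C8 stereocenter that sits next to the second enolate carbon; in boron aldols of this type the auxiliary normally overrides a β-stereocenter in the enolate, and a half that went the wrong way would give an unsymmetrical diastereomer that can be separated, so the symmetric product should be enriched by the twofold selection. Buffered peroxide work-up frees diol 9 from boron; it is silylated without delay because each hydroxyl is placed to lactonize onto the far imide.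

Step 4
Reactants: 9 (2S,3S)-1,4-bis[(4S)-4-benzyl-2-oxo-1,3-oxazolidin-3-yl]-2,3-bis[(S)-hydroxy(3-methoxy-4-triisopropylsilyloxyphenyl)methyl]butane-1,4-dione
Product: 10 (2S,3S)-1,4-bis[(4S)-4-benzyl-2-oxo-1,3-oxazolidin-3-yl]-2,3-bis[(S)-(tert-butyldimethylsilyloxy)(3-methoxy-4-triisopropylsilyloxyphenyl)methyl]butane-1,4-dione
Conditions: TBSOTf (3 equiv), 2,6-lutidine (5 equiv), CH2Cl2, −78 °C to 0 °C
Reagents that add atoms: tert-butyldimethylsilyl trifluoromethanesulfonate (TBSOTf), CC(C)(C)[Si](C)(C)OS(=O)(=O)C(F)(F)F
Why: Silyl triflate/lutidine silylation of hindered aldol hydroxyls, the usual capping of auxiliary aldol adducts; it stops retro-aldol and lactonization and marks the benzylic oxygens so that only the primary hydroxyls made in step 5 are free for ring closure. No stereocenter is touched.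

Step 5
Reactants: 10 (2S,3S)-1,4-bis[(4S)-4-benzyl-2-oxo-1,3-oxazolidin-3-yl]-2,3-bis[(S)-(tert-butyldimethylsilyloxy)(3-methoxy-4-triisopropylsilyloxyphenyl)methyl]butane-1,4-dione
Product: 11 (2R,3R)-2,3-bis[(S)-(tert-butyldimethylsilyloxy)(3-methoxy-4-triisopropylsilyloxyphenyl)methyl]butane-1,4-diol
Conditions: LiBH4 (5 equiv), MeOH (5 equiv), THF, 0 °C to rt; then aq. NH4Cl
Reagents that add atoms: none
Why: Reductive cleavage of N-acyloxazolidinones with LiBH4 (hydride attack at the exocyclic carbonyl, then reduction of the released aldehyde) should give the two primary alcohols and return auxiliary 3. The silyl ethers are inert, and the change of descriptor at C8/C8' from S to R is formal (CH2OH now ranks below C7), with no change in geometry.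

Step 6
Reactants: 11 (2R,3R)-2,3-bis[(S)-(tert-butyldimethylsilyloxy)(3-methoxy-4-triisopropylsilyloxyphenyl)methyl]butane-1,4-diol
Product: 13 (3R,4R)-3,4-bis[(S)-(tert-butyldimethylsilyloxy)(3-methoxy-4-triisopropylsilyloxyphenyl)methyl]oxolane, via monotosylate 12 (not isolated)
Conditions: TsCl (1.1 equiv), pyridine, DMAP (cat.), 0 °C to 50 °C
Reagents that add atoms: none
Why: Williamson-type cyclodehydration of a 1,4-diol: the C2 axis makes the two CH2OH groups equivalent, so sulfonylation of either gives the same monotosylate 12, which should close by 5-exo-tet attack of the remaining primary hydroxyl. The displacement is at a CH2 group, so no stereocenter is involved, and the silylated benzylic oxygens cannot compete for the furofuran-type closure.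

Step 7
Reactants: 13 (3R,4R)-3,4-bis[(S)-(tert-butyldimethylsilyloxy)(3-methoxy-4-triisopropylsilyloxyphenyl)methyl]oxolane
Product: 14 (S,S)-[(3R,4R)-oxolane-3,4-diyl]bis[(4-hydroxy-3-methoxyphenyl)methanol] (target)
Conditions: Bu4NF (6 equiv), AcOH (6 equiv), THF, 0 °C to rt
Reagents that add atoms: none
Why: Fluoride cleavage of all four Si–O bonds; the acetic acid buffer keeps the phenols protonated so that the para-hydroxybenzylic alcohols are not driven to quinone methides, and no acid or hydrogenolysis is used. No bond to a stereocenter is broken, so all four configurations are retained.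

## Compound list

1 | vanillin (4-hydroxy-3-methoxybenzaldehyde) | COc1cc(C=O)ccc1O | starting material
2 | 3-methoxy-4-(triisopropylsilyloxy)benzaldehyde | COc1cc(C=O)ccc1O[Si](C(C)C)(C(C)C)C(C)C | intermediate
3 | (S)-4-benzyl-1,3-oxazolidin-2-one | O=C1N[C@@H](Cc2ccccc2)CO1 | starting material
4 | succinyl chloride (butanedioyl dichloride) | O=C(Cl)CCC(=O)Cl | starting material
5 | N-lithio-(S)-4-benzyl-1,3-oxazolidin-2-one | [Li]N1[C@@H](Cc2ccccc2)COC1=O | intermediate (not isolated)
6 | 1,4-bis[(4S)-4-benzyl-2-oxo-1,3-oxazolidin-3-yl]butane-1,4-dione | O=C(CCC(=O)N1[C@@H](Cc2ccccc2)COC1=O)N1[C@@H](Cc2ccccc2)COC1=O | intermediate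
7 | (1Z,3Z)-1,4-bis[(4S)-4-benzyl-2-oxo-1,3-oxazolidin-3-yl]-1,4-bis(dibutylboryloxy)buta-1,3-diene (bis-enol borinate) | CCCCB(CCCC)O/C(N1[C@@H](Cc2ccccc2)COC1=O)=C\C=C(/OB(CCCC)CCCC)N1[C@@H](Cc2ccccc2)COC1=O | intermediate (not isolated)
8 | (2S,3S)-1,4-bis[(4S)-4-benzyl-2-oxo-1,3-oxazolidin-3-yl]-2,3-bis[(S)-(dibutylboryloxy)(3-methoxy-4-triisopropylsilyloxyphenyl)methyl]butane-1,4-dione (bis-aldol borinate) | COc1cc(ccc1O[Si](C(C)C)(C(C)C)C(C)C)[C@@H](OB(CCCC)CCCC)[C@@H](C(=O)N1[C@@H](Cc2ccccc2)COC1=O)[C@H](C(=O)N1[C@@H](Cc2ccccc2)COC1=O)[C@H](OB(CCCC)CCCC)c1ccc(O[Si](C(C)C)(C(C)C)C(C)C)c(OC)c1 | intermediate (not isolated)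
9 | (2S,3S)-1,4-bis[(4S)-4-benzyl-2-oxo-1,3-oxazolidin-3-yl]-2,3-bis[(S)-hydroxy(3-methoxy-4-triisopropylsilyloxyphenyl)methyl]butane-1,4-dione | COc1cc(ccc1O[Si](C(C)C)(C(C)C)C(C)C)[C@@H](O)[C@@H](C(=O)N1[C@@H](Cc2ccccc2)COC1=O)[C@H](C(=O)N1[C@@H](Cc2ccccc2)COC1=O)[C@H](O)c1ccc(O[Si](C(C)C)(C(C)C)C(C)C)c(OC)c1 | intermediate
10 | (2S,3S)-1,4-bis[(4S)-4-benzyl-2-oxo-1,3-oxazolidin-3-yl]-2,3-bis[(S)-(tert-butyldimethylsilyloxy)(3-methoxy-4-triisopropylsilyloxyphenyl)methyl]butane-1,4-dione | COc1cc(ccc1O[Si](C(C)C)(C(C)C)C(C)C)[C@@H](O[Si](C)(C)C(C)(C)C)[C@@H](C(=O)N1[C@@H](Cc2ccccc2)COC1=O)[C@H](C(=O)N1[C@@H](Cc2ccccc2)COC1=O)[C@H](O[Si](C)(C)C(C)(C)C)c1ccc(O[Si](C(C)C)(C(C)C)C(C)C)c(OC)c1 | intermediate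
11 | (2R,3R)-2,3-bis[(S)-(tert-butyldimethylsilyloxy)(3-methoxy-4-triisopropylsilyloxyphenyl)methyl]butane-1,4-diol | COc1cc(ccc1O[Si](C(C)C)(C(C)C)C(C)C)[C@@H](O[Si](C)(C)C(C)(C)C)[C@@H](CO)[C@H](CO)[C@H](O[Si](C)(C)C(C)(C)C)c1ccc(O[Si](C(C)C)(C(C)C)C(C)C)c(OC)c1 | intermediate
12 | (2R,3R)-2,3-bis[(S)-(tert-butyldimethylsilyloxy)(3-methoxy-4-triisopropylsilyloxyphenyl)methyl]-4-hydroxybutyl 4-methylbenzenesulfonate | COc1cc(ccc1O[Si](C(C)C)(C(C)C)C(C)C)[C@@H](O[Si](C)(C)C(C)(C)C)[C@@H](COS(=O)(=O)c1ccc(C)cc1)[C@H](CO)[C@H](O[Si](C)(C)C(C)(C)C)c1ccc(O[Si](C(C)C)(C(C)C)C(C)C)c(OC)c1 | intermediate (not isolated)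
13 | (3R,4R)-3,4-bis[(S)-(tert-butyldimethylsilyloxy)(3-methoxy-4-triisopropylsilyloxyphenyl)methyl]oxolane | COc1cc([C@@H](O[Si](C)(C)C(C)(C)C)[C@H]2COC[C@@H]2[C@H](O[Si](C)(C)C(C)(C)C)c2ccc(O[Si](C(C)C)(C(C)C)C(C)C)c(OC)c2)ccc1O[Si](C(C)C)(C(C)C)C(C)C | intermediate
14 | (S,S)-[(3R,4R)-oxolane-3,4-diyl]bis[(4-hydroxy-3-methoxyphenyl)methanol] | COc1cc([C@@H](O)[C@H]2COC[C@@H]2[C@H](O)c2ccc(O)c(OC)c2)ccc1O | target

## Step count and least certain steps

Total steps: 7. Longest linear sequence: 6 (steps 2 to 7; the branch through step 1 is equally long).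

**Step 3 (key step).** Three things are most likely to go wrong.
- The reaction may stall after one addition, because the second enolization or addition is slowed by the bulky borinate-bearing branch next to it.
- Facial control in the second addition may erode, because the new C8 stereocenter sits next to the reacting enolate carbon.
- An aldol oxygen may lactonize onto the far imide, or retro-aldol may occur, during work-up, since the aldehyde is electron-rich.

Fallback, setting out from 6 and returning at 10: the two additions are separated, with protection in between, so that no bis-enolate and no free aldol hydroxyl is ever present. One arm of 6 is enolized (Bu2BOTf and iPr2NEt, one equivalent each) and treated with one equivalent of 2 to give the mono-aldol adduct (2S)-1,4-bis[(4S)-4-benzyl-2-oxo-1,3-oxazolidin-3-yl]-2-[(S)-hydroxy(3-methoxy-4-triisopropylsilyloxyphenyl)methyl]butane-1,4-dione F1. Silylation (TBSOTf, 2,6-lutidine) gives its tert-butyldimethylsilyl ether F2. The remaining CH2–imide arm of F2 is then enolized and added to 2 in a separate auxiliary aldol of the usual kind to give the hydroxy silyl ether F3, which is silylated to 10.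

**Step 5.** Hydride may attack the ring carbonyl of the oxazolidinones (ring opening of the auxiliary) because both exocyclic carbonyls are flanked by a tertiary carbon and a silyloxy-bearing branch. The silyl group may also migrate from O7 to the new primary alkoxide. Fallback, setting out from 9 and returning at 11: the reduction is run before silylation (LiBH4, THF, one equivalent of H2O), where each free β-hydroxyl binds boron and delivers hydride to its own exocyclic carbonyl, to give the tetraol (2R,3R)-2,3-bis[(S)-hydroxy(3-methoxy-4-triisopropylsilyloxyphenyl)methyl]butane-1,4-diol F4. All four hydroxyls are silylated (TBSOTf, 2,6-lutidine) to the tetrakis(tert-butyldimethylsilyl) ether F5. The two primary silyl ethers are then cleaved selectively (HF·pyridine, pyridine, THF, 0 °C) to give 11.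

**Step 2.** After the first acylation the remaining acid chloride arm may close onto the imide oxygen or eliminate to a ketene, since succinyl chloride reacts in part through cyclic forms; this would give mixtures in place of clean twofold acylation. Fallback, setting out from 5 and returning at 6: 5 is acylated with fumaroyl dichloride, which cannot cyclize, to give (E)-1,4-bis[(4S)-4-benzyl-2-oxo-1,3-oxazolidin-3-yl]but-2-ene-1,4-dione F6, and hydrogenation (H2, Pd/C, EtOAc) gives 6.

**Step 7.** The two hindered secondary silyl ethers may cleave slowly, forcing long exposure of the freed phenols to fluoride. That invites 1,6-elimination to a quinone methide followed by re-addition (loss of configuration at C7) or oligomerization. Fallback, setting out from 13 and returning at 14: the secondary silyl ethers are removed first while the phenols are still masked (HF·pyridine, pyridine, THF) to give (S,S)-[(3R,4R)-oxolane-3,4-diyl]bis[(3-methoxy-4-triisopropylsilyloxyphenyl)methanol] F7. A short buffered fluoride treatment (Bu4NF, AcOH, THF, 0 °C) then frees the phenols to give 14.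

## Further compounds

F1 | step 3 | (2S)-1,4-bis[(4S)-4-benzyl-2-oxo-1,3-oxazolidin-3-yl]-2-[(S)-hydroxy(3-methoxy-4-triisopropylsilyloxyphenyl)methyl]butane-1,4-dione | COc1cc(ccc1O[Si](C(C)C)(C(C)C)C(C)C)[C@@H](O)[C@@H](C(=O)N1[C@@H](Cc2ccccc2)COC1=O)CC(=O)N1[C@@H](Cc2ccccc2)COC1=O
F2 | step 3 | (2S)-1,4-bis[(4S)-4-benzyl-2-oxo-1,3-oxazolidin-3-yl]-2-[(S)-(tert-butyldimethylsilyloxy)(3-methoxy-4-triisopropylsilyloxyphenyl)methyl]butane-1,4-dione | COc1cc(ccc1O[Si](C(C)C)(C(C)C)C(C)C)[C@@H](O[Si](C)(C)C(C)(C)C)[C@@H](C(=O)N1[C@@H](Cc2ccccc2)COC1=O)CC(=O)N1[C@@H](Cc2ccccc2)COC1=O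
F3 | step 3 | (2S,3S)-1,4-bis[(4S)-4-benzyl-2-oxo-1,3-oxazolidin-3-yl]-2-[(S)-(tert-butyldimethylsilyloxy)(3-methoxy-4-triisopropylsilyloxyphenyl)methyl]-3-[(S)-hydroxy(3-methoxy-4-triisopropylsilyloxyphenyl)methyl]butane-1,4-dione | COc1cc(ccc1O[Si](C(C)C)(C(C)C)C(C)C)[C@@H](O[Si](C)(C)C(C)(C)C)[C@@H](C(=O)N1[C@@H](Cc2ccccc2)COC1=O)[C@H](C(=O)N1[C@@H](Cc2ccccc2)COC1=O)[C@H](O)c1ccc(O[Si](C(C)C)(C(C)C)C(C)C)c(OC)c1
F4 | step 5 | (2R,3R)-2,3-bis[(S)-hydroxy(3-methoxy-4-triisopropylsilyloxyphenyl)methyl]butane-1,4-diol | COc1cc(ccc1O[Si](C(C)C)(C(C)C)C(C)C)[C@@H](O)[C@@H](CO)[C@H](CO)[C@H](O)c1ccc(O[Si](C(C)C)(C(C)C)C(C)C)c(OC)c1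
F5 | step 5 | (2R,3R)-1,4-bis(tert-butyldimethylsilyloxy)-2,3-bis[(S)-(tert-butyldimethylsilyloxy)(3-methoxy-4-triisopropylsilyloxyphenyl)methyl]butane | COc1cc(ccc1O[Si](C(C)C)(C(C)C)C(C)C)[C@@H](O[Si](C)(C)C(C)(C)C)[C@@H](CO[Si](C)(C)C(C)(C)C)[C@H](CO[Si](C)(C)C(C)(C)C)[C@H](O[Si](C)(C)C(C)(C)C)c1ccc(O[Si](C(C)C)(C(C)C)C(C)C)c(OC)c1
F6 | step 2 | (E)-1,4-bis[(4S)-4-benzyl-2-oxo-1,3-oxazolidin-3-yl]but-2-ene-1,4-dione | O=C(/C=C/C(=O)N1[C@@H](Cc2ccccc2)COC1=O)N1[C@@H](Cc2ccccc2)COC1=O
F7 | step 7 | (S,S)-[(3R,4R)-oxolane-3,4-diyl]bis[(3-methoxy-4-triisopropylsilyloxyphenyl)methanol] | COc1cc([C@@H](O)[C@H]2COC[C@@H]2[C@H](O)c2ccc(O[Si](C(C)C)(C(C)C)C(C)C)c(OC)c2)ccc1O[Si](C(C)C)(C(C)C)C(C)C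
A1 | alternative 1 | 2-(3-methoxy-4-triisopropylsilyloxyphenyl)-1,3-dithiane | COc1cc(ccc1O[Si](C(C)C)(C(C)C)C(C)C)C1SCCCS1
A2 | alternative 1 | (3S,4R)-3-[hydroxy(3-methoxy-4-triisopropylsilyloxyphenyl)methyl]-4-[2-(3-methoxy-4-triisopropylsilyloxyphenyl)-1,3-dithian-2-yl]oxolan-2-one (carbinol center not controlled) | COc1cc(ccc1O[Si](C(C)C)(C(C)C)C(C)C)C(O)[C@H]1C(=O)OC[C@@H]1C1(SCCCS1)c1ccc(O[Si](C(C)C)(C(C)C)C(C)C)c(OC)c1
A3 | alternative 2 | racemic 2,6-exo,exo-bis(4-hydroxy-3-methoxyphenyl)-cis-3,7-dioxabicyclo[3.3.0]octane-4,8-dione (one enantiomer drawn) | COc1cc(ccc1O)[C@H]1OC(=O)[C@H]2[C@@H]1C(=O)O[C@@H]2c1ccc(O)c(OC)c1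
A4 | alternative 2 | racemic 2,3-bis[hydroxy(4-hydroxy-3-methoxyphenyl)methyl]butane-1,4-diol with the relative configuration of 14 (one enantiomer drawn) | COc1cc(ccc1O)[C@@H](O)[C@@H](CO)[C@H](CO)[C@H](O)c1ccc(O)c(OC)c1
A5 | alternative 3 | [(3R,4R)-oxolane-3,4-diyl]bis[(3-methoxy-4-triisopropylsilyloxyphenyl)methanone] | COc1cc(ccc1O[Si](C(C)C)(C(C)C)C(C)C)C(=O)[C@H]1COC[C@@H]1C(=O)c1ccc(O[Si](C(C)C)(C(C)C)C(C)C)c(OC)c1
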